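**Retrosynthetic overview**
- The strategy rests on ring A: a benzene in which C5, C6, C7, C8 and C8a all carry oxygen and only C4a carries carbon (C4). It is cut into a trioxygenated three-carbon carbene unit (C5 to C7), one CO (C8) and a two-carbon methoxy alkynoate (C8a, C4a with C4).
- Ring C (the 4-pyranone) is opened at O1–C2 to an ortho-hydroxyaryl 1,3-diketone, and at C3–C4 to the ring A benzoate and the methyl ketone of ring B (O-benzyl acetosyringone).
- The phenol that CO delivers at C8 is methylated to a pentamethoxybenzoate with a mirror plane through C4a and C7, so cleavage of either ortho methyl ether gives the same C8a phenol.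
- Carbene complex 6 comes from 1,2-dimethoxyethene, Cr(CO)6 and Me3OBF4; alkyne 11 comes from methoxyacetylene and methyl chloroformate.
- Ring order: ring B is bought, ring A is built in step 5, ring C is closed last in step 10.

Key step: step 5

Assumption: alkoxyalkynes 9 and 11 hydrate and polymerise readily, so both are handled as cold anhydrous solutions and used at once.

**Step 1**
Reactants: 1 1,1,2-trimethoxyethane
Product: 2 (Z)-1,2-dimethoxyethene
Conditions: TMSOTf, i-Pr2NEt, CH2Cl2, 0 °C to rt; fractional distillation
Reagents that add atoms: none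
Why: Silyl triflate-mediated conversion of a dimethyl acetal into its methyl enol ether (ionisation to the oxocarbenium ion, then loss of the alpha proton to the amine) should give the enol ether, whose more stable Z isomer is collected by distillation.

**Step 2**
Reactants: 2 (Z)-1,2-dimethoxyethene; 3 chromium hexacarbonyl Cr(CO)6
Product: 6 pentacarbonyl[(2Z)-1,2,3-trimethoxyprop-2-en-1-ylidene]chromium, via (Z)-1,2-dimethoxyvinyllithium 4 (not isolated), via lithium acyl chromate 5 (not isolated)
Conditions: t-BuLi, THF, −78 °C; Cr(CO)6, THF, −78 to −20 °C; then Me3OBF4, CH2Cl2, 0 °C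
Reagents that add atoms: trimethyloxonium tetrafluoroborate, C[O+](C)C.F[B-](F)(F)F
Why: Fischer carbene synthesis: the enol ether is lithiated at an oxygen-bearing carbon with retention of geometry, the vinyllithium adds to a CO ligand of Cr(CO)6 and the acyl chromate is O-methylated, all kept cold so that 4 does not lose LiOMe.

**Step 3**
Reactants: 7 chloroacetaldehyde dimethyl acetal (2-chloro-1,1-dimethoxyethane)
Product: 9 methoxyacetylene, via sodium methoxyacetylide 8 (not isolated)
Conditions: NaNH2 (3 equiv), liq. NH3, −33 °C; NH3 off; cold brine, −70 °C; distilled into THF at −78 °C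
Reagents that add atoms: none
Why: Double elimination with NaNH2 (methanol, then HCl) is the standard route from alpha-haloacetals to alkoxyacetylenes, and the acetylide formed by the third equivalent is protonated on quench.

**Step 4**
Reactants: 9 methoxyacetylene
Product: 11 methyl 3-methoxyprop-2-ynoate, via lithium methoxyacetylide 10 (not isolated)
Conditions: n-BuLi, THF, −78 °C; cannulated into ClCO2Me, THF, −78 to −30 °C
Reagents that add atoms: methyl chloroformate, COC(=O)Cl
Why: C-Acylation of a lithium acetylide with a chloroformate should give the alkynoate, and inverse addition to excess chloroformate keeps the acetylide from adding to the product.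

**Step 5**
Reactants: 6 pentacarbonyl[(2Z)-1,2,3-trimethoxyprop-2-en-1-ylidene]chromium; 11 methyl 3-methoxyprop-2-ynoate
Product: 13 methyl 3-hydroxy-2,4,5,6-tetramethoxybenzoate, via tricarbonylchromium arene complex 12 (not isolated)
Conditions: THF, 50 °C, Ar; then air, Et2O, rt
Reagents that add atoms: none
Why: Proposed new method: Loss of one CO from 6 should let alkyne 11 bind and insert into the Cr=C bond (C4a–C5), a CO ligand then inserts into the new carbene (C8a–C8) to give a metal-bound dienylketene, and tautomerisation of the cyclised dienone gives the phenol, first as Cr(CO)3 complex 12, which air frees. The closest known reaction type is the Dötz benzannulation of alkenyl(alkoxy)carbene complexes of zerovalent chromium with alkynes, which has not been shown for a trioxygenated alkenyl carbene combined with an alkoxy alkynoate. Ring A closes by 6π-electrocyclisation of the dienylketene, the ketene carbon bonding to the enol ether CH (C7–C8). No stereocentre is formed, and the enol ether geometry is erased when C7 becomes aromatic. The step needs the ester-bearing alkyne carbon to join the carbene carbon; the push-pull polarisation of 11 should secure this, because the carbon beta to the alkyne methoxy group is the nucleophilic end and its attack leaves chromium on the methoxy-bearing carbon as a donor-stabilised carbene next to the inserting CO. CO insertion must also outrun closure to a five-membered ring, which chromium, an alkenyl carbene and a methoxy (not amino) donor favour.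

**Step 6**
Reactants: 13 methyl 3-hydroxy-2,4,5,6-tetramethoxybenzoate
Product: 14 methyl 2,3,4,5,6-pentamethoxybenzoate
Conditions: MeI, K2CO3, acetone, reflux
Reagents that add atoms: iodomethane, CI
Why: Williamson O-methylation of the phenoxide should proceed cleanly, as the ester and the aryl methyl ethers are inert to carbonate.

**Step 7**
Reactants: 15 acetosyringone
Product: 16 1-[4-(benzyloxy)-3,5-dimethoxyphenyl]ethan-1-one
Conditions: BnBr, K2CO3, DMF, rt
Reagents that add atoms: benzyl bromide, BrCc1ccccc1
Why: Williamson O-benzylation masks the acidic phenol so that only the methyl ketone is deprotonated in the next step.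

**Step 8**
Reactants: 14 methyl 2,3,4,5,6-pentamethoxybenzoate; 16 1-[4-(benzyloxy)-3,5-dimethoxyphenyl]ethan-1-one
Product: 18 1-[4-(benzyloxy)-3,5-dimethoxyphenyl]-3-(2,3,4,5,6-pentamethoxyphenyl)propane-1,3-dione, via sodium diketonate 17 (not isolated)
Conditions: NaH (3 equiv), THF, reflux; then aq. HCl, 0 °C
Reagents that add atoms: none
Why: Crossed Claisen condensation forms C3–C4: the enolate of 16 acylates at the ester of 14 and deprotonation of the product to 17 drives the equilibrium, as in the classical flavone route through ortho-methoxybenzoyl acetophenones.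

**Step 9**
Reactants: 18 1-[4-(benzyloxy)-3,5-dimethoxyphenyl]-3-(2,3,4,5,6-pentamethoxyphenyl)propane-1,3-dione
Product: 19 1-(2-hydroxy-3,4,5,6-tetramethoxyphenyl)-3-(4-hydroxy-3,5-dimethoxyphenyl)propane-1,3-dione
Conditions: BCl3 (4 equiv), C6HMe5 (3 equiv), CH2Cl2, −78 to 0 °C; then H2O
Reagents that add atoms: none
Why: Chelation-directed ether cleavage: boron held between the ring A carbonyl oxygen and one flanking methoxy oxygen delivers chloride to that methyl group only (either ortho group gives the same phenol), while BCl3 with pentamethylbenzene as cation trap removes the benzyl ether and spares non-chelated aryl methyl ethers.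

**Step 10**
Reactants: 19 1-(2-hydroxy-3,4,5,6-tetramethoxyphenyl)-3-(4-hydroxy-3,5-dimethoxyphenyl)propane-1,3-dione
Product: 20 4'-hydroxy-3',5,5',6,7,8-hexamethoxyflavone
Conditions: cat. H2SO4, AcOH, 60 °C
Reagents that add atoms: none
Why: Acid-catalysed cyclodehydration, the closing stage of the Baker–Venkataraman flavone synthesis, adds the C8a phenol to the ring B-side carbonyl (O1–C2) and loses water to form ring C, under conditions that should not cleave the 5-methoxy group.

**Compound list**
1 | 1,1,2-trimethoxyethane | COCC(OC)OC | starting material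
2 | (Z)-1,2-dimethoxyethene | CO/C=C\OC | intermediate
3 | chromium hexacarbonyl Cr(CO)6 | O=C=[Cr](=C=O)(=C=O)(=C=O)(=C=O)=C=O | starting material
4 | (Z)-1,2-dimethoxyvinyllithium | CO/C=C(\OC)[Li] | intermediate
5 | lithium pentacarbonyl[(2Z)-2,3-dimethoxyprop-2-enoyl]chromate | CO/C=C(\OC)C([O-])=[Cr](=C=O)(=C=O)(=C=O)(=C=O)=C=O.[Li+] | intermediate
6 | pentacarbonyl[(2Z)-1,2,3-trimethoxyprop-2-en-1-ylidene]chromium | CO/C=C(\OC)C(OC)=[Cr](=C=O)(=C=O)(=C=O)(=C=O)=C=O | intermediate
7 | chloroacetaldehyde dimethyl acetal | COC(CCl)OC | starting material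
8 | sodium methoxyacetylide | COC#C[Na] | intermediate
9 | methoxyacetylene | COC#C | intermediate
10 | lithium methoxyacetylide | COC#C[Li] | intermediate
11 | methyl 3-methoxyprop-2-ynoate | COC#CC(=O)OC | intermediate
12 | tricarbonyl(η6-arene)chromium complex of 13 (η6 bond written as a dot) | COC(=O)c1c(OC)c(O)c(OC)c(OC)c1OC.O=C=[Cr](=C=O)=C=O | intermediate
13 | methyl 3-hydroxy-2,4,5,6-tetramethoxybenzoate | COC(=O)c1c(OC)c(O)c(OC)c(OC)c1OC | intermediate
14 | methyl 2,3,4,5,6-pentamethoxybenzoate | COC(=O)c1c(OC)c(OC)c(OC)c(OC)c1OC | intermediate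
15 | acetosyringone, 1-(4-hydroxy-3,5-dimethoxyphenyl)ethan-1-one | CC(=O)c1cc(OC)c(O)c(OC)c1 | starting material
16 | 1-[4-(benzyloxy)-3,5-dimethoxyphenyl]ethan-1-one | CC(=O)c1cc(OC)c(OCc2ccccc2)c(OC)c1 | intermediate
17 | sodium (Z)-enolate of 18 | COc1cc(C(=O)/C=C(\[O-])c2c(OC)c(OC)c(OC)c(OC)c2OC)cc(OC)c1OCc1ccccc1.[Na+] | intermediate
18 | 1-[4-(benzyloxy)-3,5-dimethoxyphenyl]-3-(2,3,4,5,6-pentamethoxyphenyl)propane-1,3-dione | COc1cc(C(=O)CC(=O)c2c(OC)c(OC)c(OC)c(OC)c2OC)cc(OC)c1OCc1ccccc1 | intermediate
19 | 1-(2-hydroxy-3,4,5,6-tetramethoxyphenyl)-3-(4-hydroxy-3,5-dimethoxyphenyl)propane-1,3-dione | COc1cc(C(=O)CC(=O)c2c(O)c(OC)c(OC)c(OC)c2OC)cc(OC)c1O | intermediate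
20 | 4'-hydroxy-3',5,5',6,7,8-hexamethoxyflavone | COc1cc(-c2cc(=O)c3c(OC)c(OC)c(OC)c(OC)c3o2)cc(OC)c1O | target

**Step count**
Total: 10 steps. Longest linear sequence: 7 steps (1, 2, 5, 6, 8, 9, 10; the alkyne branch 3, 4, 5, 6, 8, 9, 10 is equally long).

**Steps most likely to fail**

1. Step 5 (Proposed new method). The alkyne may insert with the reverse orientation, the vinylcarbene may close to a five-membered ring without taking up CO, or the push-pull alkyne may oligomerise at the metal before it inserts. The fallback uses known chemistry, sets out from acetosyringone 15, comes back at 14 and makes steps 1 to 6 unnecessary. Dakin oxidation of 15 (H2O2, aq. NaOH) would give 2,6-dimethoxybenzene-1,4-diol F1, and FeCl3 in water would oxidise it to 2,6-dimethoxy-1,4-benzoquinone F2. Thiele–Winter acetoxylation (Ac2O, cat. H2SO4) would add the fifth oxygen and give 3,5-dimethoxybenzene-1,2,4-triyl triacetate F3. Deacetylation and methylation in one pot (Me2SO4, aq. NaOH, MeOH, N2) would give pentamethoxybenzene F4. Lithiation of its single ring C–H between two methoxy groups (n-BuLi, TMEDA, THF, 0 °C) and quench with ClCO2Me would give 14.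

2. Step 2. Vinyllithium 4 carries lithium anti to the beta methoxy group and may lose LiOMe to give methoxyacetylide faster than it adds to the sparingly soluble Cr(CO)6. The fallback sets out from 3 and comes back at 6; it reverses the polarity, with chromium as nucleophile and the three-carbon unit as acyl electrophile. Methyl methoxyacetate would be formylated (HCO2Me, NaH, THF) to methyl 2-methoxy-3-oxopropanoate F5, held as its sodium enolate, and O-methylated (Me2SO4, K2CO3, DMF) to methyl (2Z)-2,3-dimethoxyprop-2-enoate F6. Saponification (LiOH, THF/H2O) would give (2Z)-2,3-dimethoxyprop-2-enoic acid F7, and (COCl)2 with cat. DMF in CH2Cl2 would give (2Z)-2,3-dimethoxyprop-2-enoyl chloride F8. Reduction of 3 with NaC10H8 (2 equiv, THF, −78 °C) would give disodium pentacarbonylchromate F9, that is Na2Cr(CO)5. Acylation with F8 would give sodium pentacarbonyl[(2Z)-2,3-dimethoxyprop-2-enoyl]chromate F10, and Me3OBF4 would then give 6.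

3. Step 9. Boron may be tied up as a diketonate chelate, so that cleavage is no longer steered to one ortho methoxy group and the second ortho or vicinal methyl ethers are also cleaved. The fallback sets out from 14 and comes back at 19; the ortho ether is unmasked on the ester, where a single carbonyl directs, and the benzyl groups are removed by hydrogenolysis. BCl3 (1.1 equiv, CH2Cl2, −78 to 0 °C) on 14 would give methyl 2-hydroxy-3,4,5,6-tetramethoxybenzoate F11. BnBr, K2CO3 in DMF would give methyl 2-(benzyloxy)-3,4,5,6-tetramethoxybenzoate F12. Claisen condensation with 16 (NaH, THF, reflux) would give 1-[2-(benzyloxy)-3,4,5,6-tetramethoxyphenyl]-3-[4-(benzyloxy)-3,5-dimethoxyphenyl]propane-1,3-dione F13. H2 over Pd/C in EtOAc would remove both benzyl groups and give 19.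

**Further compounds**
F1 | step 5 | 2,6-dimethoxybenzene-1,4-diol | COc1cc(O)cc(OC)c1O
F2 | step 5 | 2,6-dimethoxy-1,4-benzoquinone | COC1=CC(=O)C=C(OC)C1=O
F3 | step 5 | 3,5-dimethoxybenzene-1,2,4-triyl triacetate | CC(=O)Oc1cc(OC)c(OC(C)=O)c(OC)c1OC(C)=O
F4 | step 5 | pentamethoxybenzene | COc1cc(OC)c(OC)c(OC)c1OC
F5 | step 2 | methyl 2-methoxy-3-oxopropanoate | COC(C=O)C(=O)OC
F6 | step 2 | methyl (2Z)-2,3-dimethoxyprop-2-enoate | CO/C=C(\OC)C(=O)OC
F7 | step 2 | (2Z)-2,3-dimethoxyprop-2-enoic acid | CO/C=C(\OC)C(=O)O
F8 | step 2 | (2Z)-2,3-dimethoxyprop-2-enoyl chloride | CO/C=C(\OC)C(=O)Cl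
F9 | step 2 | disodium pentacarbonylchromate Na2Cr(CO)5 | [Na+].[Na+].O=C=[Cr-2](=C=O)(=C=O)(=C=O)=C=O
F10 | step 2 | sodium pentacarbonyl[(2Z)-2,3-dimethoxyprop-2-enoyl]chromate | CO/C=C(\OC)C([O-])=[Cr](=C=O)(=C=O)(=C=O)(=C=O)=C=O.[Na+]
F11 | step 9 | methyl 2-hydroxy-3,4,5,6-tetramethoxybenzoate | COC(=O)c1c(O)c(OC)c(OC)c(OC)c1OC
F12 | step 9 | methyl 2-(benzyloxy)-3,4,5,6-tetramethoxybenzoate | COC(=O)c1c(OCc2ccccc2)c(OC)c(OC)c(OC)c1OC
F13 | step 9 | 1-[2-(benzyloxy)-3,4,5,6-tetramethoxyphenyl]-3-[4-(benzyloxy)-3,5-dimethoxyphenyl]propane-1,3-dione | COc1cc(C(=O)CC(=O)c2c(OCc3ccccc3)c(OC)c(OC)c(OC)c2OC)cc(OC)c1OCc1ccccc1
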